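The cyclohexane ring (C5–C10, elemane numbering) is cut at C9–C10 and C5–C6 into a four-carbon unit C6–C9 and a two-carbon unit C5=C10. The key step exploits two features of this ring: oxygen on C6 and on C8, flanking C7 (the pattern of a 1,3-dioxygenated diene), and carbon substituents on both C10 and C5. One Diels–Alder reaction of silyloxy diene 11, which carries the future lactone carbons as an alkyne on C7, with enantiopure menthyloxy butenolide 3 forms both bonds and sets C10 and C6. The butenolide's acetal and lactone carbons then become the vinyl and isopropenyl (later acrylic acid) groups.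

Key step: step 6

Remark: elemane numbering (C1–C15) is used throughout and β is the face of the C10 methyl group; it is assumed that acetal 3 crystallises as its (5R) epimer with (−)-menthol, as the 4-unsubstituted analogue does.

Step 1
Reactants: 1 5-hydroxy-4-methylfuran-2(5H)-one; 2 (−)-menthol
Product: 3 (5R)-5-[(1R,2S,5R)-menthyloxy]-4-methylfuran-2(5H)-one
Conditions: camphorsulfonic acid (cat.), toluene, reflux, Dean–Stark; crystallisation from hexane
Reagents that add atoms: none
Why: Acid-catalysed acetal exchange of the pseudo-acid; the acetal epimers interconvert through the oxocarbenium ion and the (5R) epimer should be collected by crystallisation.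

Step 2
Reactants: 4 ethynyltriisopropylsilane; 5 methyloxirane (racemic)
Product: 7 5-(triisopropylsilyl)pent-4-yn-2-ol (racemic), via lithium (triisopropylsilyl)acetylide 6 (not isolated)
Conditions: n-BuLi, THF, −78 °C; then 5, DMPU, −78 → 25 °C; H2O
Reagents that add atoms: none
Why: SN2 opening of the epoxide at its CH2 terminus by the acetylide (epoxide alkynylation); the carbinol centre is destroyed in step 3.

Step 3
Reactants: 7 5-(triisopropylsilyl)pent-4-yn-2-ol
Product: 8 5-(triisopropylsilyl)pent-4-yn-2-one
Conditions: Dess–Martin periodinane, CH2Cl2, 0 → 25 °C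
Reagents that add atoms: none
Why: Dess–Martin oxidation under neutral conditions should avoid base-mediated isomerisation of the β,γ-alkynyl ketone to the allenyl ketone.

Step 4
Reactants: 8 5-(triisopropylsilyl)pent-4-yn-2-one
Product: 10 (E)-3-[(tert-butyldimethylsilyloxy)methylidene]-5-(triisopropylsilyl)pent-4-yn-2-one, via sodium hydroxymethylene enolate 9 (not isolated)
Conditions: NaH, HCO2Et, Et2O, 0 → 25 °C; then TBSCl, THF, 0 °C
Reagents that add atoms: ethyl formate CCOC=O; tert-butyldimethylsilyl chloride CC(C)(C)[Si](C)(C)Cl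
Why: Crossed Claisen formylation at the more acidic propargylic α-CH2 gives the chelated sodium enolate, and O-silylation should give the vinylogous silyl ester with the silyloxy group trans to acetyl (E), the less hindered isomer.

Step 5
Reactants: 10 (E)-silyloxymethylidene ketone
Product: 11 (1E)-1-(tert-butyldimethylsilyloxy)-3-(triisopropylsilyloxy)-2-[(triisopropylsilyl)ethynyl]buta-1,3-diene
Conditions: TIPSOTf, Et3N, CH2Cl2, 0 °C
Reagents that add atoms: triisopropylsilyl trifluoromethanesulfonate CC(C)[Si](OS(=O)(=O)C(F)(F)F)(C(C)C)C(C)C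
Why: Soft enolisation of the methyl ketone, the only enolisable position, gives the 2-silyloxy diene without touching the C6=C7 geometry.

Step 6
Reactants: 11 silyloxy diene; 3 (5R)-menthyloxy butenolide
Product: 12 cis-fused cycloadduct (lactone acetal C4(=O)–O–C1H(OMen) spanning C5 and C10; 10β-methyl; 5β-H; 6α-OTBS; C7=C8 TIPS enol ether; 7-(TIPS-ethynyl))
Conditions: CH2Cl2, BHT (cat.), 13 kbar, 40 °C
Reagents that add atoms: none
Why: Concerted normal-electron-demand Diels–Alder reaction: the terminal CH2 of the 1,3-dioxygenated diene (C9, largest HOMO coefficient) bonds to the β-carbon of the butenolide (methyl-bearing C10) and the silyloxy-bearing terminus (C6) to its α-carbon (C5). The closest known reaction type is the thermal cycloaddition of 1-alkoxy-3-silyloxy dienes to 5-alkoxyfuran-2(5H)-ones, run here at high pressure because the β-methyl group retards the dienophile. The cyclohexene ring is closed by suprafacial [4+2] cycloaddition, giving the cis-fused bicyclic lactone acetal. C10 and C5 arise cis from the ring-locked (Z) alkene, with the absolute sense fixed by attack on the face anti to the menthyloxy group of the (5R) acetal carbon; C6 is set by the endo transition state (lactone carbonyl under the diene), which puts the silyloxy group cis to C4 and C1. The step needs regio-, endo and π-facial selectivity, secured by the single activating carbonyl, secondary orbital overlap and the acetal substituent; the C5 configuration (C4 on the α face) is corrected in step 8.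

Step 7
Reactants: 12 cycloadduct
Product: 13 lactol (C4 methyl hemiketal; C1 menthyl acetal retained)
Conditions: MeLi (1.1 equiv), THF, −78 °C; H2O
Reagents that add atoms: methyllithium [Li]C
Why: Mono-addition of the organolithium to the lactone stops at the lithium lactolate at −78 °C; silyl enol ether, acetal and silyl alkyne are inert, and the new hemiketal centre is lost in step 8.

Step 8
Reactants: 13 lactol
Product: 17 10α-vinyl-5β-isopropenyl diene (5α-H; 6α-OTBS; enol ether and silyl alkyne unchanged), via keto aldehyde 14 (not isolated), via cis vinyl ketone 15 (not isolated), via trans vinyl ketone 16 (not isolated)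
Conditions: Ph3PCH3Br (6 equiv), KOtBu (5.5 equiv), toluene, 0 °C, then 70 °C
Reagents that add atoms: methyltriphenylphosphonium bromide [Br-].C[P+](c1ccccc1)(c1ccccc1)c1ccccc1
Why: Wittig methylenation of a lactol: base opens the hemiketal to the methyl ketone and the menthyl hemiacetal alkoxide, which loses mentholate to give the aldehyde, methylenated at 0 °C; on heating with excess KOtBu the ketone equilibrates at C5 and the less hindered equatorial acetyl epimer (5α-H, trans to O6 and to the C10 vinyl group) should be methylenated preferentially (Curtin–Hammett), while the pseudo-equatorial C6–O bond is poorly aligned for β-elimination.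

Step 9
Reactants: 17 vinyl isopropenyl diene
Product: 19 8β-alcohol (axial OH; 7β-alkynyl, 7α-H), via 8-ketone 18 (not isolated)
Conditions: TBAF (1.05 equiv), AcOH (1.05 equiv), THF, −40 °C; then L-selectride, −78 °C; H2O
Reagents that add atoms: none
Why: Fluoride cleaves the silyl enol ether fastest and axial protonation of the enolate at C7 should give the ketone with the equatorial alkynyl group trans to O6; L-selectride, attacking from the equatorial side because the axial face is blocked by the syn-axial C10 methyl group, reduces it at once to the axial 8β-alcohol before the α-alkynyl ketone can epimerise.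

Step 10
Reactants: 19 8β-alcohol; 20 angelic acid
Product: 21 8α-angelate
Conditions: PPh3, DIAD, toluene, 0 → 25 °C
Reagents that add atoms: none
Why: Mitsunobu esterification: SN2 displacement of the axial oxyphosphonium group by angelate from the open equatorial direction inverts C8 under neutral conditions that should not isomerise the (Z)-acid.

Step 11
Reactants: 21 8α-angelate
Product: 22 6α-hydroxy-7β-ethynyl compound
Conditions: TBAF, AcOH, THF, 0 → 25 °C
Reagents that add atoms: none
Why: Fluoride removes the O-silyl and C-silyl groups; the buffer protects the angelate, whose 1,3-diequatorial relation to O6 excludes acyl migration.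

Step 12
Reactants: 22 homopropargylic alcohol
Product: 23 trans-fused α-methylene γ-lactone (6α,12-olide) with 5β-isopropenyl
Conditions: PdCl2 (10 mol %), SnCl2 (10 mol %), PPh3 (20 mol %), CO (7 atm), MeCN, 75 °C
Reagents that add atoms: carbon monoxide [C-]#[O+]
Why: Palladium-catalysed hydroxyl-directed cyclocarbonylation of a trans-2-ethynylcyclohexanol: the alkoxycarbonyl–palladium species from O6 and CO adds syn across the only alkyne (5-exo) and protonolysis gives the exocyclic methylene lactone; no stereocentre is touched and O8 is already acylated, so only the 6,12-lactone can form.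

Step 13
Reactants: 23 methylene lactone
Product: 24 allylic alcohol (C15 hydroxymethyl on the 2-propenyl group at C5)
Conditions: SeO2 (0.5 equiv), t-BuOOH, salicylic acid (cat.), CH2Cl2, 25 °C
Reagents that add atoms: tert-butyl hydroperoxide CC(C)(C)OO
Why: Allylic oxidation (ene reaction then [2,3] shift) should attack the electron-rich 1,1-disubstituted isopropenyl group at its methyl group; the vinyl group has no allylic hydrogen and the lactone and angelate alkenes are electron-poor.

Step 14
Reactants: 24 allylic alcohol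
Product: 26 target 8α-(angeloyloxy)-6α,12-elemanolide-1,3,11(13)-trien-15-oic acid, via enal 25 (not isolated)
Conditions: TEMPO (cat.), PhI(OAc)2, CH2Cl2, 25 °C; then NaClO2, NaH2PO4, 2-methyl-2-butene, t-BuOH–H2O
Reagents that add atoms: sodium chlorite [Na+].[O-]Cl=O
Why: Oxoammonium oxidation gives the enal and Pinnick oxidation with a hypochlorite scavenger converts it into the acrylic acid without touching the lactone, the angelate or the alkenes.

Compound list
1 | 5-hydroxy-4-methylfuran-2(5H)-one | CC1=CC(=O)OC1O | starting material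
2 | (−)-menthol, (1R,2S,5R) | C[C@@H]1CC[C@H]([C@@H](C1)O)C(C)C | starting material
3 | (5R)-5-[(1R,2S,5R)-menthyloxy]-4-methylfuran-2(5H)-one | C[C@@H]1CC[C@H]([C@@H](C1)O[C@@H]2OC(=O)C=C2C)C(C)C | intermediate
4 | ethynyltriisopropylsilane | C#C[Si](C(C)C)(C(C)C)C(C)C | starting material
5 | methyloxirane (racemic) | CC1CO1 | starting material
6 | lithium (triisopropylsilyl)acetylide (not isolated) | [Li+].[C-]#C[Si](C(C)C)(C(C)C)C(C)C | intermediate
7 | 5-(triisopropylsilyl)pent-4-yn-2-ol (racemic) | CC(O)CC#C[Si](C(C)C)(C(C)C)C(C)C | intermediate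
8 | 5-(triisopropylsilyl)pent-4-yn-2-one | CC(=O)CC#C[Si](C(C)C)(C(C)C)C(C)C | intermediate
9 | sodium enolate of 3-formyl-5-(triisopropylsilyl)pent-4-yn-2-one (not isolated) | [Na+].[O-]/C=C(\C(C)=O)C#C[Si](C(C)C)(C(C)C)C(C)C | intermediate
10 | (E)-3-[(tert-butyldimethylsilyloxy)methylidene]-5-(triisopropylsilyl)pent-4-yn-2-one | CC(=O)/C(C#C[Si](C(C)C)(C(C)C)C(C)C)=C/O[Si](C)(C)C(C)(C)C | intermediate
11 | (1E)-1-(tert-butyldimethylsilyloxy)-3-(triisopropylsilyloxy)-2-[(triisopropylsilyl)ethynyl]buta-1,3-diene | C=C(O[Si](C(C)C)(C(C)C)C(C)C)/C(C#C[Si](C(C)C)(C(C)C)C(C)C)=C/O[Si](C)(C)C(C)(C)C | intermediate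
12 | cis-fused cycloadduct, lactone menthyl acetal (10β-Me, 5β-H, 6α-OTBS) | C[C@@]12CC(O[Si](C(C)C)(C(C)C)C(C)C)=C(C#C[Si](C(C)C)(C(C)C)C(C)C)[C@H](O[Si](C)(C)C(C)(C)C)[C@@H]1C(=O)O[C@H]2O[C@@H]1C[C@H](C)CC[C@H]1C(C)C | intermediate
13 | lactol (C4 methyl hemiketal, epimer mixture at C4) | C[C@@]12CC(O[Si](C(C)C)(C(C)C)C(C)C)=C(C#C[Si](C(C)C)(C(C)C)C(C)C)[C@H](O[Si](C)(C)C(C)(C)C)[C@@H]1C(C)(O)O[C@H]2O[C@@H]1C[C@H](C)CC[C@H]1C(C)C | intermediate
14 | keto aldehyde (10α-formyl, 5α-acetyl; not isolated) | O=C[C@]1(C)CC(O[Si](C(C)C)(C(C)C)C(C)C)=C(C#C[Si](C(C)C)(C(C)C)C(C)C)[C@H](O[Si](C)(C)C(C)(C)C)[C@@H]1C(C)=O | intermediate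
15 | cis vinyl ketone (10α-vinyl, 5α-acetyl; not isolated) | C=C[C@]1(C)CC(O[Si](C(C)C)(C(C)C)C(C)C)=C(C#C[Si](C(C)C)(C(C)C)C(C)C)[C@H](O[Si](C)(C)C(C)(C)C)[C@@H]1C(C)=O | intermediate
16 | trans vinyl ketone (10α-vinyl, 5β-acetyl; not isolated) | C=C[C@]1(C)CC(O[Si](C(C)C)(C(C)C)C(C)C)=C(C#C[Si](C(C)C)(C(C)C)C(C)C)[C@H](O[Si](C)(C)C(C)(C)C)[C@H]1C(C)=O | intermediate
17 | 10α-vinyl-5β-isopropenyl silyl enol ether | C=C[C@]1(C)CC(O[Si](C(C)C)(C(C)C)C(C)C)=C(C#C[Si](C(C)C)(C(C)C)C(C)C)[C@H](O[Si](C)(C)C(C)(C)C)[C@H]1C(C)=C | intermediate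
18 | 8-ketone (7β-alkynyl; not isolated) | C=C[C@]1(C)CC(=O)[C@@H](C#C[Si](C(C)C)(C(C)C)C(C)C)[C@H](O[Si](C)(C)C(C)(C)C)[C@H]1C(C)=C | intermediate
19 | 8β-alcohol | C=C[C@]1(C)C[C@@H](O)[C@@H](C#C[Si](C(C)C)(C(C)C)C(C)C)[C@H](O[Si](C)(C)C(C)(C)C)[C@H]1C(C)=C | intermediate
20 | angelic acid, (Z)-2-methylbut-2-enoic acid | C/C=C(/C)C(=O)O | starting material
21 | 8α-angelate | C=C[C@]1(C)C[C@H](OC(=O)/C(C)=C\C)[C@@H](C#C[Si](C(C)C)(C(C)C)C(C)C)[C@H](O[Si](C)(C)C(C)(C)C)[C@H]1C(C)=C | intermediate
22 | 6α-hydroxy-7β-ethynyl 8α-angelate | C=C[C@]1(C)C[C@H](OC(=O)/C(C)=C\C)[C@@H](C#C)[C@H](O)[C@H]1C(C)=C | intermediate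
23 | 6α,12-olide with 5β-isopropenyl | C=C[C@]1(C)C[C@H](OC(=O)/C(C)=C\C)[C@H]2C(=C)C(=O)O[C@@H]2[C@H]1C(C)=C | intermediate
24 | C15 allylic alcohol | C=C[C@]1(C)C[C@H](OC(=O)/C(C)=C\C)[C@H]2C(=C)C(=O)O[C@@H]2[C@H]1C(=C)CO | intermediate
25 | C15 enal (not isolated) | C=C[C@]1(C)C[C@H](OC(=O)/C(C)=C\C)[C@H]2C(=C)C(=O)O[C@@H]2[C@H]1C(=C)C=O | intermediate
26 | target acid | C=C[C@]1(C)C[C@H](OC(=O)/C(C)=C\C)[C@H]2C(=C)C(=O)O[C@@H]2[C@H]1C(=C)C(=O)O | target

Total step count: 14. Longest linear sequence: 13 steps (steps 2–14, from ethynyltriisopropylsilane and methyloxirane).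

Steps most likely to fail

Step 6. The β-methyl group may make the cycloaddition so slow that the silyloxy diene decomposes before it reacts, or endo and facial selectivity may erode under forcing conditions. The fallback sets out from 11 and uses a more reactive open-chain dienophile. (Z)-3-Methylpent-2-en-4-ynal F1 (from commercial (Z)-3-methylpent-2-en-4-yn-1-ol with MnO2) should add to 11 in toluene at 80 °C to give the racemic endo cycloadduct aldehyde F2. Lindlar catalyst (Pd on CaCO3, Pb(OAc)2-poisoned) with H2 reduces the terminal alkyne to the racemic vinyl aldehyde F3, MeMgBr gives the carbinol F4, and Dess–Martin oxidation gives the racemic cis vinyl ketone F5. Preparative chromatography on a chiral stationary phase supplies 15, where the fallback comes back to the route; 15 is then epimerised and methylenated under the conditions of step 8.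

Step 8. Epimerisation at C5 may be incomplete or unselective, and the keto aldehyde may undergo aldol closure or lose silanol under the basic, hot conditions. The fallback sets out from 12 and sets C5 by kinetic protonation. Me(MeO)NH·HCl with AlMe3 (CH2Cl2, 0 °C) opens the lactone acetal to the aldehyde Weinreb amide F6. Ph3P=CH2 (THF, −78 → 0 °C) gives the cis vinyl Weinreb amide F7. LDA (THF, −78 °C) followed by 2,6-di-tert-butylphenol protonates the amide enolate on the α face, anti to the axial C10 methyl group, to give the trans vinyl Weinreb amide F8. MeMgBr then gives 16, where the fallback comes back to the route; non-basic methylenation with Cp2TiMe2 (toluene, 70 °C) converts 16 into 17.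

Step 10. The activated axial alcohol may eliminate to the enyne, or substitution may be sluggish with partial (Z) to (E) isomerisation of the acid. The fallback sets out from 18, isolated by running the desilylation of step 9 without hydride. SmI2 in THF/i-PrOH reduces 18 under thermodynamic control to the equatorial 8α-alcohol F9. Yamaguchi esterification of F9 with 20 (2,4,6-trichlorobenzoyl chloride, Et3N; then DMAP, toluene, 80 °C) acylates with retention and comes back to the route at 21.

Further compounds
F1 | step 6 | (Z)-3-methylpent-2-en-4-ynal | C#C/C(C)=C\C=O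
F2 | step 6 | racemic endo cycloadduct aldehyde (10α-ethynyl, 5α-formyl, 6α-OTBS; relative configuration shown) | C#C[C@]1(C)CC(O[Si](C(C)C)(C(C)C)C(C)C)=C(C#C[Si](C(C)C)(C(C)C)C(C)C)[C@H](O[Si](C)(C)C(C)(C)C)[C@@H]1C=O
F3 | step 6 | racemic vinyl aldehyde (relative configuration shown) | C=C[C@]1(C)CC(O[Si](C(C)C)(C(C)C)C(C)C)=C(C#C[Si](C(C)C)(C(C)C)C(C)C)[C@H](O[Si](C)(C)C(C)(C)C)[C@@H]1C=O
F4 | step 6 | racemic methyl carbinol (carbinol epimers; relative configuration shown) | C=C[C@]1(C)CC(O[Si](C(C)C)(C(C)C)C(C)C)=C(C#C[Si](C(C)C)(C(C)C)C(C)C)[C@H](O[Si](C)(C)C(C)(C)C)[C@@H]1C(C)O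
F5 | step 6 | racemic cis vinyl ketone (racemate of 15; relative configuration shown) | C=C[C@]1(C)CC(O[Si](C(C)C)(C(C)C)C(C)C)=C(C#C[Si](C(C)C)(C(C)C)C(C)C)[C@H](O[Si](C)(C)C(C)(C)C)[C@@H]1C(C)=O
F6 | step 8 | aldehyde Weinreb amide (10α-formyl, 5α-amide) | O=C[C@]1(C)CC(O[Si](C(C)C)(C(C)C)C(C)C)=C(C#C[Si](C(C)C)(C(C)C)C(C)C)[C@H](O[Si](C)(C)C(C)(C)C)[C@@H]1C(=O)N(C)OC
F7 | step 8 | cis vinyl Weinreb amide | C=C[C@]1(C)CC(O[Si](C(C)C)(C(C)C)C(C)C)=C(C#C[Si](C(C)C)(C(C)C)C(C)C)[C@H](O[Si](C)(C)C(C)(C)C)[C@@H]1C(=O)N(C)OC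
F8 | step 8 | trans vinyl Weinreb amide (5α-H) | C=C[C@]1(C)CC(O[Si](C(C)C)(C(C)C)C(C)C)=C(C#C[Si](C(C)C)(C(C)C)C(C)C)[C@H](O[Si](C)(C)C(C)(C)C)[C@H]1C(=O)N(C)OC
F9 | step 10 | 8α-alcohol (equatorial OH) | C=C[C@]1(C)C[C@H](O)[C@@H](C#C[Si](C(C)C)(C(C)C)C(C)C)[C@H](O[Si](C)(C)C(C)(C)C)[C@H]1C(C)=C
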